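**Plan**

1. Retrosynthesis first removes the two benzyl groups on ring B (ester and C2 ether) and the two O–CH3 bonds on ring A (C2', C4'). It then opens ring A at C1'–C6', the bond between the carbon carrying the depside carbonyl and the carbon carrying propyl.
2. This works because ring A (C1'–C6') has oxygen on C2' and C4', the ester carbonyl on C1' and propyl on C6'. Together with the ester carbon it is C1–C10 of a folded 3,5,7-trioxodecanoate (C2 = C1', C7 = C6').
3. The open chain is then cut at the ester C(=O)–O bond (acylketene plus ring-B phenol) and at C4–C5 and C6–C7 (acetyl and butanoyl units on 2,2,6-trimethyl-1,3-dioxin-4-one).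
4. Forward: the dioxinone is acylated twice; divarinol is carboxylated and protected as the benzyl ester / 2-O-benzyl ether with the 4-OH free; thermolysis joins them as an aryl triketo ester. Ring A, the only ring made, is then closed on the finished ester, followed by methylation and hydrogenolysis.
5. Stereochemistry: the target has no stereocentre and no stereogenic double bond, so the given SMILES is one achiral compound and nothing has to be set. The two sp3 centres of the aldol adduct vanish on aromatisation.

Key step: step 10

Remark: reagents that only deliver a protecting group, a methyl group or a one-carbon unit are named under "Reagents that add atoms" and carry no compound number.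

**Route**

Step 1
Reactants: 1 2,2,6-trimethyl-4H-1,3-dioxin-4-one; 2 acetyl chloride
Product: 3 2,2-dimethyl-6-(2-oxopropyl)-4H-1,3-dioxin-4-one
Conditions: LiHMDS (2 equiv), THF, −78 °C; then AcCl, −78 → −20 °C; aq HCl
Reagents that add atoms: none
Why: Kinetic deprotonation of the 6-methyl group gives the lithium dienolate, whose terminal carbon is C-acylated by the acid chloride (vinylogous Claisen-type acylation), and the second equivalent of base holds the more acidic β-keto product as its enolate so that it is not acylated again.

Step 2
Reactants: 4 butanoyl chloride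
Product: 5 N-methoxy-N-methylbutanamide
Conditions: MeNH(OMe)·HCl, Et3N (2.2 equiv), CH2Cl2, 0 °C → rt
Reagents that add atoms: N,O-dimethylhydroxylamine hydrochloride, CNOC.Cl
Why: N-acylation of the amine by the acid chloride (Weinreb amide formation) should give an acyl donor that stops cleanly at the ketone stage in step 3.

Step 3
Reactants: 3 2,2-dimethyl-6-(2-oxopropyl)-4H-1,3-dioxin-4-one; 5 N-methoxy-N-methylbutanamide
Product: 6 6-(2,4-dioxoheptyl)-2,2-dimethyl-4H-1,3-dioxin-4-one
Conditions: LDA (2.2 equiv), THF, −78 °C; then 5, −78 → −40 °C; aq HCl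
Reagents that add atoms: none
Why: Double deprotonation gives a dianion whose terminal (methyl-derived) carbon is the more reactive site, so Claisen-type C-acylation occurs there (dianion γ-acylation), and the chelated tetrahedral Weinreb adduct prevents over-addition and proton transfer from the product.

Step 4
Reactants: 7 5-propylbenzene-1,3-diol (divarinol)
Product: 8 2,4-dihydroxy-6-propylbenzoic acid (divaric acid)
Conditions: MeOMgOCO2Me (2 M in DMF), 120 °C; then cold aq HCl
Reagents that add atoms: methyl magnesium carbonate, COC(=O)O[Mg]OC
Why: Chelation-driven ortho-carboxylation of the resorcinol (Kolbe–Schmitt-type reaction with methyl magnesium carbonate, as used for the pentyl homologue) should place the carboxyl ortho to one hydroxyl and para to the other, the magnesium salicylate chelate pulling the equilibrium over.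

Step 5
Reactants: 8 2,4-dihydroxy-6-propylbenzoic acid
Product: 9 benzyl 2,4-dihydroxy-6-propylbenzoate
Conditions: BnBr (1.05 equiv), KHCO3, DMF, rt
Reagents that add atoms: benzyl bromide, BrCc1ccccc1
Why: Potassium hydrogencarbonate ionises only the carboxylic acid, and the carboxylate is alkylated by benzyl bromide (SN2 O-alkylation) while both phenols stay protonated.

Step 6
Reactants: 9 benzyl 2,4-dihydroxy-6-propylbenzoate
Product: 10 benzyl 2-hydroxy-4-(prop-2-en-1-yloxy)-6-propylbenzoate
Conditions: allyl bromide (1.1 equiv), K2CO3 (1.1 equiv), acetone, rt → 50 °C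
Reagents that add atoms: allyl bromide, C=CCBr
Why: Williamson etherification under limiting base: the 4-hydroxyl is the more acidic and freely accessible phenol, whereas the 2-hydroxyl is held in a hydrogen bond to the ester carbonyl and should stay untouched.

Step 7
Reactants: 10 benzyl 2-hydroxy-4-(prop-2-en-1-yloxy)-6-propylbenzoate
Product: 11 benzyl 2-(benzyloxy)-4-(prop-2-en-1-yloxy)-6-propylbenzoate
Conditions: BnBr, Cs2CO3, DMF, 50 °C
Reagents that add atoms: benzyl bromide, BrCc1ccccc1
Why: Williamson etherification of the remaining chelated phenol, which needs the stronger caesium carbonate–DMF pair and mild heating; the allyl ether and benzyl ester are stable to these conditions.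

Step 8
Reactants: 11 benzyl 2-(benzyloxy)-4-(prop-2-en-1-yloxy)-6-propylbenzoate
Product: 12 benzyl 2-(benzyloxy)-4-hydroxy-6-propylbenzoate
Conditions: Pd(PPh3)4 (3 mol %), morpholine, THF, rt
Reagents that add atoms: none
Why: Tsuji–Trost deallylation: Pd(0) ionises the allyl aryl ether to a π-allyl complex and the phenoxide, morpholine takes up the allyl group, and the benzyl ether and benzyl ester do not ionise under these conditions.

Step 9
Reactants: 6 6-(2,4-dioxoheptyl)-2,2-dimethyl-4H-1,3-dioxin-4-one; 12 benzyl 2-(benzyloxy)-4-hydroxy-6-propylbenzoate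
Product: 14 benzyl 2-(benzyloxy)-6-propyl-4-[(3,5,7-trioxodecanoyl)oxy]benzoate, via diketo acylketene 13 (not isolated)
Conditions: PhMe, 110 °C, slow addition of 6 to 12 (1.5 equiv, ca. 1 M), Ar; solvent removed, crude 14 used at once without chromatography
Reagents that add atoms: none
Why: Thermal retro-hetero-Diels–Alder cleavage of the dioxinone releases acetone and the acylketene, and the phenol adds across the unhindered ketene carbon (acylketene capture, as in aryl acetoacetate formation from dioxinones), so the ester C–O bond is made before its carbonyl acquires two ortho substituents; the high phenol concentration favours this bimolecular capture over cyclisation of the ketene onto its own enol.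

Step 10
Reactants: 14 benzyl 2-(benzyloxy)-6-propyl-4-[(3,5,7-trioxodecanoyl)oxy]benzoate
Product: 16 benzyl 2-(benzyloxy)-4-[(2,4-dihydroxy-6-propylbenzoyl)oxy]-6-propylbenzoate, via cyclic aldol adduct 15 (not isolated)
Conditions: Et3N (30 mol %), CH2Cl2, 0 °C → rt; then TFA (1 equiv), rt
Reagents that add atoms: none
Why: Triethylamine enolises the C2 methylene, which is flanked by the aryl ester and the C3 ketone, and this carbon adds to the C7 ketone to give the cyclic aldol adduct 15; acid then eliminates the tertiary hydroxyl and the C3 and C5 carbonyls enolise, so the new C2–C7 bond becomes the C1'–C6' bond of an aromatic 2,4-dihydroxy-6-propylbenzoate. The closest known reaction type is the biomimetic aldol aromatisation of alkyl 3,5,7-trioxoalkanoates to resorcylates (orsellinate-type polyketide cyclisation). The one ring formed, carbocyclic ring A, closes in a 6-(enolendo)-exo-trig mode. No stereocentre survives, since the two sp3 centres of 15 are formed without control and both are erased by aromatisation. The selectivity needed is aldol closure (C2 onto C7) over Claisen closure (C6 onto C1) and pyranone lactonisation (C5 enol oxygen onto C1), both of which would expel the ring-B aryloxide; it should be secured because a ketone is the better acceptor for a carbon nucleophile than the ester carbonyl, because a catalytic amine in an aprotic medium supplies neither alkoxide nor any other external nucleophile, because the ring-B ester is twisted out of conjugation by its two ortho substituents and so makes the aryloxide only a moderate leaving group, and because irreversible aromatisation drains the reversible aldol manifold. The benzyl ether and benzyl ester of ring B are inert to both reagents.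

Step 11
Reactants: 16 benzyl 2-(benzyloxy)-4-[(2,4-dihydroxy-6-propylbenzoyl)oxy]-6-propylbenzoate
Product: 17 benzyl 2-(benzyloxy)-4-[(2,4-dimethoxy-6-propylbenzoyl)oxy]-6-propylbenzoate
Conditions: MeI (excess), K2CO3, acetone, reflux
Reagents that add atoms: iodomethane, CI
Why: Williamson O-methylation of the only two free hydroxyls in the molecule; the 4'-phenol reacts readily, the chelated 2'-phenol needs excess reagent at reflux, and the di-ortho-substituted aryl ester is shielded from the heterogeneous carbonate.

Step 12
Reactants: 17 benzyl 2-(benzyloxy)-4-[(2,4-dimethoxy-6-propylbenzoyl)oxy]-6-propylbenzoate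
Product: 18 4-[(2,4-dimethoxy-6-propylbenzoyl)oxy]-2-hydroxy-6-propylbenzoic acid (target)
Conditions: H2 (1 atm), 10% Pd/C, EtOAc, rt
Reagents that add atoms: none
Why: Catalytic hydrogenolysis cleaves both benzylic C–O bonds (ester and ether) and should leave the aryl ester, the methyl ethers and the arenes untouched at ambient pressure.

**Compound list**

1 | 2,2,6-trimethyl-4H-1,3-dioxin-4-one | CC1=CC(=O)OC(C)(C)O1 | starting material
2 | acetyl chloride | CC(=O)Cl | starting material
3 | 2,2-dimethyl-6-(2-oxopropyl)-4H-1,3-dioxin-4-one | CC(=O)CC1=CC(=O)OC(C)(C)O1 | intermediate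
4 | butanoyl chloride | CCCC(=O)Cl | starting material
5 | N-methoxy-N-methylbutanamide | CCCC(=O)N(C)OC | intermediate
6 | 6-(2,4-dioxoheptyl)-2,2-dimethyl-4H-1,3-dioxin-4-one | CCCC(=O)CC(=O)CC1=CC(=O)OC(C)(C)O1 | intermediate
7 | 5-propylbenzene-1,3-diol (divarinol) | CCCc1cc(O)cc(O)c1 | starting material
8 | 2,4-dihydroxy-6-propylbenzoic acid (divaric acid) | CCCc1cc(O)cc(O)c1C(=O)O | intermediate
9 | benzyl 2,4-dihydroxy-6-propylbenzoate | CCCc1cc(O)cc(O)c1C(=O)OCc1ccccc1 | intermediate
10 | benzyl 2-hydroxy-4-(prop-2-en-1-yloxy)-6-propylbenzoate | CCCc1cc(OCC=C)cc(O)c1C(=O)OCc1ccccc1 | intermediate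
11 | benzyl 2-(benzyloxy)-4-(prop-2-en-1-yloxy)-6-propylbenzoate | CCCc1cc(OCC=C)cc(OCc2ccccc2)c1C(=O)OCc1ccccc1 | intermediate
12 | benzyl 2-(benzyloxy)-4-hydroxy-6-propylbenzoate | CCCc1cc(O)cc(OCc2ccccc2)c1C(=O)OCc1ccccc1 | intermediate
13 | 3,5,7-trioxodec-1-en-1-one (diketo acylketene) | CCCC(=O)CC(=O)CC(=O)C=C=O | intermediate (not isolated)
14 | benzyl 2-(benzyloxy)-6-propyl-4-[(3,5,7-trioxodecanoyl)oxy]benzoate | CCCC(=O)CC(=O)CC(=O)CC(=O)Oc1cc(CCC)c(C(=O)OCc2ccccc2)c(OCc2ccccc2)c1 | intermediate
15 | benzyl 2-(benzyloxy)-4-[(2-hydroxy-4,6-dioxo-2-propylcyclohexane-1-carbonyl)oxy]-6-propylbenzoate (cyclic aldol adduct, mixture of stereoisomers) | CCCC1(O)CC(=O)CC(=O)C1C(=O)Oc1cc(CCC)c(C(=O)OCc2ccccc2)c(OCc2ccccc2)c1 | intermediate (not isolated)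
16 | benzyl 2-(benzyloxy)-4-[(2,4-dihydroxy-6-propylbenzoyl)oxy]-6-propylbenzoate | CCCc1cc(O)cc(O)c1C(=O)Oc1cc(CCC)c(C(=O)OCc2ccccc2)c(OCc2ccccc2)c1 | intermediate
17 | benzyl 2-(benzyloxy)-4-[(2,4-dimethoxy-6-propylbenzoyl)oxy]-6-propylbenzoate | CCCc1cc(OC)cc(OC)c1C(=O)Oc1cc(CCC)c(C(=O)OCc2ccccc2)c(OCc2ccccc2)c1 | intermediate
18 | 4-[(2,4-dimethoxy-6-propylbenzoyl)oxy]-2-hydroxy-6-propylbenzoic acid | CCCc1cc(OC(=O)c2c(CCC)cc(OC)cc2OC)cc(O)c1C(=O)O | target

**Step count**

Total steps: 12. Longest linear sequence: 9 steps (7 → 8 → 9 → 10 → 11 → 12 → 14 → 16 → 17 → 18, steps 4–12).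

**Steps most likely to fail**

Step 10 (key step). The enolised triketo ester may partition towards acyl substitution at C1, by Claisen ring closure or by lactonisation of the C5 enol oxygen, with loss of the ring-B aryloxide, instead of aldol closure. The fallback gives up building ring A on the ester and makes the hindered ester by direct acylation. It sets out from 9: exhaustive O-methylation (MeI, K2CO3, acetone, reflux) should give benzyl 2,4-dimethoxy-6-propylbenzoate F1, and hydrogenolysis (H2, Pd/C, EtOAc) the acid 2,4-dimethoxy-6-propylbenzoic acid F2. Trifluoroacetic anhydride in toluene at room temperature would convert F2 into the mixed anhydride 2,4-dimethoxy-6-propylbenzoic trifluoroacetic anhydride F3 (not isolated), whose electron-rich acyl group is transferred to phenol 12. This returns to the route at 17.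

Step 9. Capture of the acylketene by the enol oxygen of its own chain, closing a 4-hydroxypyran-2-one, may outrun addition of the weakly nucleophilic phenol, and the aryl ester may lose aryloxide by the same lactonisation at 110 °C. The fallback aromatises first and forms the ester by capture of a quinoketene. It sets out from 6: triethylamine in CH2Cl2 should close the ring with the dioxinone intact (its C5 adds to the butanoyl ketone) to give 7-hydroxy-2,2-dimethyl-5-propyl-4H-1,3-benzodioxin-4-one F4, and methylation (MeI, K2CO3, acetone) 7-methoxy-2,2-dimethyl-5-propyl-4H-1,3-benzodioxin-4-one F5. Irradiation of F5 (300 nm, CH2Cl2, rt) in the presence of 12 expels acetone to give the quinoketene 3-methoxy-6-(oxomethylidene)-5-propylcyclohexa-2,4-dien-1-one F6 (not isolated), which 12 traps as benzyl 2-(benzyloxy)-4-[(2-hydroxy-4-methoxy-6-propylbenzoyl)oxy]-6-propylbenzoate F7. Methylation of its one phenol under the conditions of step 11 returns to the route at 17.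

Step 3. Incomplete dianion formation, O-acylation, or proton transfer from the acidic product to unreacted dianion may hold the terminal C-acylation at low conversion. The fallback replaces the acylation by an aldol addition and an oxidation. It sets out from 3: the same dianion (LDA, 2.2 equiv, THF, −78 °C) should add to butanal to give 6-(4-hydroxy-2-oxoheptyl)-2,2-dimethyl-4H-1,3-dioxin-4-one F8 (racemic; the carbinol centre is removed again). Dess–Martin periodinane in CH2Cl2 would oxidise it to the diketone, returning to the route at 6.

**Further compounds**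

F1 | step 10 | benzyl 2,4-dimethoxy-6-propylbenzoate | CCCc1cc(OC)cc(OC)c1C(=O)OCc1ccccc1
F2 | step 10 | 2,4-dimethoxy-6-propylbenzoic acid | CCCc1cc(OC)cc(OC)c1C(=O)O
F3 | step 10 | 2,4-dimethoxy-6-propylbenzoic trifluoroacetic anhydride | CCCc1cc(OC)cc(OC)c1C(=O)OC(=O)C(F)(F)F
F4 | step 9 | 7-hydroxy-2,2-dimethyl-5-propyl-4H-1,3-benzodioxin-4-one | CCCc1cc(O)cc2OC(C)(C)OC(=O)c12
F5 | step 9 | 7-methoxy-2,2-dimethyl-5-propyl-4H-1,3-benzodioxin-4-one | CCCc1cc(OC)cc2OC(C)(C)OC(=O)c12
F6 | step 9 | 3-methoxy-6-(oxomethylidene)-5-propylcyclohexa-2,4-dien-1-one | O=C=C1C(=O)C=C(OC)C=C1CCC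
F7 | step 9 | benzyl 2-(benzyloxy)-4-[(2-hydroxy-4-methoxy-6-propylbenzoyl)oxy]-6-propylbenzoate | CCCc1cc(OC)cc(O)c1C(=O)Oc1cc(CCC)c(C(=O)OCc2ccccc2)c(OCc2ccccc2)c1
F8 | step 3 | 6-(4-hydroxy-2-oxoheptyl)-2,2-dimethyl-4H-1,3-dioxin-4-one | CCCC(O)CC(=O)CC1=CC(=O)OC(C)(C)O1
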